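**Assumption:** the target SMILES contains no stereogenic element (achiral, C24H28O8), so there is no enantiomer to select and no stereocontrol is needed. Nothing below has been run; yields and selectivities are expectations.

## Retrosynthetic overview

1. The obvious cut, two acylphloroglucinol monomers plus formaldehyde, gives a statistical mixture of three dimers and is not used.
2. Instead the bridging CH2 is an aryl methyl group already on ring A: the Ar–CH2–Ar bond is made by adding ring B (6) to an o-quinone methide released from the benzylic acetate 8.
3. Acetate 8 comes from the symmetric 3,5-dimethyl ring-A ketone 3 by DDQ benzylic C–H acetoxylation (the bold step).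
4. Ketone 3 comes from commercial 2',6'-dihydroxy-4'-methoxyacetophenone by double C-methylation; 6 comes from phloracetophenone by mono C-prenylation.
5. No rings are formed; both benzene rings are bought intact. The order is: functionalise ring A, functionalise ring B, oxidise, join.

## Route

**Step 1**
Reactants: 1, 2',6'-dihydroxy-4'-methoxyacetophenone; 2, iodomethane
Product: 3, 1-(2,6-dihydroxy-4-methoxy-3,5-dimethylphenyl)ethanone (symmetric; both ring C–H positions methylated)
Conditions: NaOMe (3.0 equiv), MeI (2.3 equiv), MeOH, 0 → 45 °C, 12 h; then 1 M HCl; chromatography (mono-C-methyl by-product resubmitted)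
Reagents that add atoms: iodomethane, CI (two CH3 groups)
Why: Nuclear C-methylation of a phloroglucinol phenoxide in protic solvent; the chelated OH groups resist O-alkylation, and the two free ring carbons are the only sites that can re-aromatise after alkylation.

**Step 2**
Reactants: 4, 2',4',6'-trihydroxyacetophenone (phloracetophenone); 5, prenyl bromide (1-bromo-3-methylbut-2-ene)
Product: 6, 1-[2,4,6-trihydroxy-3-(3-methylbut-2-en-1-yl)phenyl]ethanone (3-prenylphloracetophenone; one aromatic C–H left)
Conditions: 4 (1.5 equiv), 10% aq KOH, prenyl bromide (1.0 equiv, slow addition), 0 °C, 2 h; then 1 M HCl; chromatography (excess 4 recovered)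
Reagents that add atoms: prenyl bromide, CC(C)=CCBr (C5H9 unit)
Why: Classical C-prenylation of a phloroglucinol phenoxide; water solvates the phenoxide oxygens and favours SN2 C-alkylation to the linear prenyl group, and excess 4 limits diprenylation.

**Step 3 (key oxidation)**
Reactants: 3, 1-(2,6-dihydroxy-4-methoxy-3,5-dimethylphenyl)ethanone; 7, acetic acid
Product: 8, (3-acetyl-2,4-dihydroxy-6-methoxy-5-methylphenyl)methyl acetate (one of the two equivalent ArCH3 groups converted to ArCH2OAc)
Conditions: DDQ (0.95 equiv), AcOH/1,4-dioxane 1:4, 15 °C → rt, 1 h, until DDQ is consumed; filter off DDQH2, concentrate below 30 °C (toluene azeotrope to remove AcOH); crude 8 used at once in step 4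
Reagents that add atoms: acetic acid, CC(=O)O (the acetoxy group)
Why: Proposed new method: DDQ abstracts a benzylic hydride from one ArCH3 of 3 (cation stabilised by ortho-OH, ortho-OMe and para-OH, with the acetyl group meta) to give a quinone methide that AcOH traps as acetate 8. The electron-poor acetate is less prone to a second oxidation than a benzylic ether, and sub-stoichiometric DDQ limits aldehyde and bis-oxidation products. The symmetry of 3 makes the choice of methyl irrelevant, and the prenyl-bearing partner is absent, so DDQ cannot convert it to a chromene. Closest known reaction types: DDQ benzylic acetoxylation/alkoxylation of o- and p-cresols, and DDQ dehydrogenation of o-prenyl acylphloroglucinols to chromenes (same o-quinone methide formation).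

**Step 4 (union)**
Reactants: 8, (3-acetyl-2,4-dihydroxy-6-methoxy-5-methylphenyl)methyl acetate; 6, 3-prenylphloracetophenone
Product: 9, mallotojaponin, 1-[3-[(3-acetyl-2,4-dihydroxy-6-methoxy-5-methylphenyl)methyl]-2,4,6-trihydroxy-5-(3-methylbut-2-enyl)phenyl]ethanone
Conditions: 8 (1.0 equiv), 6 (1.3 equiv), NaOAc (3 equiv), 1,4-dioxane, 65 °C, 3 h, Ar; aq NH4Cl work-up; chromatography
Reagents that add atoms: none (acetate is the leaving group; C13H16O6 + C13H16O4 → C24H28O8 + AcOH)
Why: o-Quinone methide Friedel–Crafts (Michael-type) arylation: mild base and heat eliminate acetate from the o-hydroxybenzyl acetate, and the single free, doubly OH-flanked ring carbon of 6 adds and re-aromatises. Ring A has no aromatic C–H and 6 has only one, so only the cross-dimer can form. The acetate-buffered medium avoids acid-induced chroman formation from the prenyl group.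

## Compound list

1 | 2',6'-dihydroxy-4'-methoxyacetophenone | COc1cc(O)c(C(C)=O)c(O)c1 | starting material
2 | iodomethane | CI | starting material (reagent)
3 | 1-(2,6-dihydroxy-4-methoxy-3,5-dimethylphenyl)ethanone | COc1c(C)c(O)c(C(C)=O)c(O)c1C | intermediate
4 | 2',4',6'-trihydroxyacetophenone | CC(=O)c1c(O)cc(O)cc1O | starting material
5 | prenyl bromide | CC(C)=CCBr | starting material (reagent)
6 | 1-[2,4,6-trihydroxy-3-(3-methylbut-2-en-1-yl)phenyl]ethanone | CC(=O)c1c(O)cc(O)c(CC=C(C)C)c1O | intermediate
7 | acetic acid | CC(=O)O | starting material (reagent)
8 | (3-acetyl-2,4-dihydroxy-6-methoxy-5-methylphenyl)methyl acetate | COc1c(C)c(O)c(C(C)=O)c(O)c1COC(C)=O | intermediate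
9 | mallotojaponin | COc1c(C)c(O)c(C(C)=O)c(O)c1Cc1c(O)c(CC=C(C)C)c(O)c(C(C)=O)c1O | target

## Summary

Total steps: 4 (two monomer preparations, one oxidation, one convergent coupling).
Longest linear sequence: 3 (step 1 → step 3 → step 4).

Steps most likely to fail, with fallbacks that change the approach:

1. **Step 3, DDQ benzylic acetoxylation.** Risks are sluggish hydride abstraction from the acetyl-deactivated ring, over-oxidation to the aldehyde, oxidation of both methyl groups, and quinone methide self-condensation. Fallback: build the benzylic carbon by C–C bond formation instead of C–H oxidation. Stop step 1 at the mono-C-methyl compound (2,6-dihydroxy-4-methoxy-3-methylacetophenone), aminomethylate its last free ring position (Mannich, Eschenmoser's salt or CH2O/Me2NH), then quaternise with MeI and warm with 6 so the ammonium salt releases the same o-quinone methide.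
2. **Step 4, quinone methide arylation.** Risks are quinone methide oligomerisation, O- instead of C-alkylation, prenyl cyclisation to a chroman, and methylene-bridge exchange giving homodimers. Fallback: reorder the route. Couple 8 with excess phloracetophenone 4 (no prenyl group present) to give the desprenyl dimer, then C-prenylate last (prenyl bromide, aq KOH) at the only aromatic C–H left in the molecule.
3. **Step 1, double C-methylation.** Risks are mixtures of mono-, di- and gem-dimethyl (dearomatised) products. Fallback: build 3 by ring acylation instead of ring alkylation: Friedel–Crafts acetylation of 2,4-dimethylphloroglucinol (Ac2O, BF3·OEt2), then selective methylation of the non-chelated 4-OH (Me2SO4, K2CO3, acetone).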